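The amounts first: the flask is charged with 0.950 equiv of coupling partner, less than one equivalent, so the partner is the limiting reagent, and each mole of it that is spent gives a mole of product.

all flasks: substrate 0.085 M
- north-east: coupling partner 0.64 equiv; catalyst 0.08 mol%; run made earlier
- south: coupling partner 1.4 equiv; catalyst 0.08 mol%; run made earlier
- north-west: coupling partner 0.95 equiv; catalyst 0.04 mol%; run made earlier
- flask: coupling partner 0.950 equiv; catalyst 0.08 mol%

| north-east: time / h | north-east: product / % | south: time / h | south: product / % | north-west: time / h | north-west: product / % |
|---|---|---|---|---|---|
| 1.00 | 1.3 | 2.50 | 13.9 | 1.00 | 1.0 |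
| 3.00 | 7.9 | 5.00 | 28.9 | 3.00 | 5.6 |
| 6.00 | 17.0 | 8.00 | 43.4 | 6.00 | 13.5 |
| 8.00 | 22.8 | 10.0 | 51.3 | 8.00 | 19.8 |
| 12.0 | 30.7 | 12.0 | 57.0 | 12.0 | 29.7 |

(readings scatter by 0.5 percentage points)

- apparent order in coupling partner when 20% of the substrate are converted (percent change of the rate of making product for one percent more coupling partner charged)

- candidate steps: substrate + catalyst <-> catalyst + intermediate; coupling partner + catalyst + intermediate -> catalyst + product; 2 catalyst <-> resting dimer
- what has left substrate counts as converted, also if it is not yet product

The candidate steps are these: substrate passes reversibly on the catalyst into intermediate, partner turns intermediate into product on the catalyst, and two catalyst join reversibly into resting dimer. The ledger at 20% conversion therefore has two entries, intermediate and product, and the readings show product only.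

In the north-east run, which has the flask's catalyst loading, product climbs between 3.00 h and 6.00 h by a fraction 0.0303 h⁻¹ of the charge. Drawn back, that line meets zero at the lag, the delay of product behind the start, read as 0.396 h. Scaled to the flask's partner charge, the slope becomes 0.0450 h⁻¹.

So this reckoning puts the product entry at the end of the lag at about 1.78%, a small debit against the partner charge. If the flask reaches 20% inside the lag, nearly all of the converted substrate is intermediate, which is made by a step without partner, and this reckoning puts the order just under one. If it gets there later, product takes a larger entry and the order can be lower. The reckoning here commits to the first, as a choice.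

The forecast differs: 0.85, with “product is about 11–12 %”.

The flask gives 0.98.

    substrate + catalyst ⇌ catalyst + intermediate (K = 3.10, k = 4.30 M⁻¹ s⁻¹)
    coupling partner + catalyst + intermediate → catalyst + product (k = 7.10 M⁻² s⁻¹)
    2 catalyst ⇌ resting dimer, settled at all times (K = 5500 M⁻¹)

The flask reaches 20% conversion at 0.331 h, earlier than the lag of 0.396 h read from the north-east run. The same lag and slope put product in the flask at 7.22% after 2.00 h, and the flask then holds 6.99%.

The earlier runs and the new flask are simulated on assumed constants; noise was put on by code.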